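**Retrosynthetic overview**
- Last step: proton-initiated cationic bicyclization of the fully assembled acyclic C25 chain (as from geranylfarnesyl diphosphate). Ring A closes first, then ring B; the cascade stops at C8 because the formyl group deactivates C13=C14, and proton loss gives the Δ8(9) alkene.
- The butenolide is closed before that by lactonization of a (Z)-γ-hydroxy enoate. C16 and the C15–C16 bond come from an asymmetric vinylogous Mukaiyama aldol reaction.
- Aldol partners: a C20 silyl dienol ether and a (Z)-formyl acrylate.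
- The dienol ether comes from farnesyl bromide and methylglyoxal dimethyl acetal (C11–C12), then an ethylidene Wittig reaction (C13=C14). The formyl acrylate comes from furan-3-ylmethanol by singlet-oxygen oxidation.
- Ring order: lactone, then ring A, then ring B.

Assumption: the facial sense of both chiral promoters is assigned by analogy with simpler substrates and has not been verified for these; the antipodal promoter is used if it proves opposite.

**Step 1**
Reactants: 1 (2E,6E)-farnesyl bromide; 2 1,1-dimethoxypropan-2-one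
Product: 3 (5E,9E)-1,1-dimethoxy-6,10,14-trimethylpentadeca-5,9,13-trien-2-one
Conditions: LiN(iPr)2, THF, −78 °C; then 1, DMPU, −78 to 0 °C
Reagents that add atoms: none
Why: The kinetic lithium enolate of 2 forms at the methyl group and displaces the primary allylic bromide by SN2 (ketone enolate alkylation), installing C12 without touching the E-alkenes.

**Step 2**
Reactants: 3 (5E,9E)-1,1-dimethoxy-6,10,14-trimethylpentadeca-5,9,13-trien-2-one
Product: 5 (2E,5E,9E)-2-ethylidene-6,10,14-trimethylpentadeca-5,9,13-trienal, via dimethyl acetal 4 (not isolated)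
Conditions: EtPPh3Br, KN(SiMe3)2, THF, −78 °C to rt; then 1 M HCl, THF, rt
Reagents that add atoms: ethyltriphenylphosphonium bromide CC[P+](c1ccccc1)(c1ccccc1)c1ccccc1.[Br-]; water O
Why: Wittig olefination of the acetal-activated ketone with the non-stabilised ethylidene ylide builds C13=C14, and the acid work-up hydrolyses the allylic acetal and equilibrates the enal to the E isomer (this geometry is erased again in step 3).

**Step 3**
Reactants: 5 (2E,5E,9E)-2-ethylidene-6,10,14-trimethylpentadeca-5,9,13-trienal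
Product: 6 (1E,5E,9E)-1-(tert-butyldimethylsilyloxy)-2-ethenyl-6,10,14-trimethylpentadeca-1,5,9,13-tetraene
Conditions: TBSOTf, Et3N, CH2Cl2, 0 °C to rt
Reagents that add atoms: tert-butyldimethylsilyl trifluoromethanesulfonate CC(C)(C)[Si](C)(C)OS(=O)(=O)C(F)(F)F
Why: O-silylation of the enal and amine-mediated γ-deprotonation at the C15 methyl (soft enolisation) give the linear silyl dienol ether whose terminal carbon is the nucleophile for the vinylogous aldol reaction.

**Step 4**
Reactants: 7 furan-3-ylmethanol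
Product: 8 3-[(triethylsilyloxy)methyl]furan
Conditions: TESCl, imidazole, CH2Cl2, 0 °C
Reagents that add atoms: chlorotriethylsilane CC[Si](Cl)(CC)CC
Why: Standard silyl ether formation protects the primary alcohol (the future C25 hydroxyl) for steps 5 to 7.

**Step 5**
Reactants: 8 3-[(triethylsilyloxy)methyl]furan
Product: 9 5-hydroxy-4-[(triethylsilyloxy)methyl]furan-2(5H)-one
Conditions: O2, hν, rose bengal (cat.), iPr2NEt, CH2Cl2, −78 °C
Reagents that add atoms: dioxygen O=O
Why: [4+2] addition of singlet oxygen to the furan and Kornblum–DeLaMare-type fragmentation of the endoperoxide by the hindered base at the less hindered C–H give the 4-substituted 5-hydroxybutenolide regioselectively.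

**Step 6**
Reactants: 9 5-hydroxy-4-[(triethylsilyloxy)methyl]furan-2(5H)-one
Product: 10 methyl (2Z)-3-formyl-4-(triethylsilyloxy)but-2-enoate
Conditions: Me3SiCHN2, MeOH/toluene, 0 °C, dark; used at once
Reagents that add atoms: (trimethylsilyl)diazomethane C[Si](C)(C)C=[N+]=[N-]
Why: Neutral O-methylation of the ring-opened acid tautomer of the pseudo-acid (diazoalkane esterification) traps the cis formyl ester without base or acid that would isomerise it.

**Step 7**
Reactants: 6 (1E,5E,9E)-1-(tert-butyldimethylsilyloxy)-2-ethenyl-6,10,14-trimethylpentadeca-1,5,9,13-tetraene; 10 methyl (2Z)-3-formyl-4-(triethylsilyloxy)but-2-enoate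
Product: 12 (2E,5E,9E)-6,10,14-trimethyl-2-{2-[(2R)-5-oxo-3-[(triethylsilyloxy)methyl]-2,5-dihydrofuran-2-yl]ethylidene}pentadeca-5,9,13-trienal, via hydroxy ester 11 (not isolated)
Conditions: (S)-4-(indol-3-ylmethyl)-2-phenyl-3-tosyl-1,3,2-oxazaborolidin-5-one (50 mol%, from N-tosyl-(S)-tryptophan and PhBCl2), iPrOH, EtCN, −78 °C; then PPTS, CH2Cl2, rt
Reagents that add atoms: none
Why: Vinylogous Mukaiyama aldol reaction in which the boron-bound aldehyde is shielded on its Si face by the indole, so the terminal carbon of 6 adds to the Re face and sets C16 as R with an E enal; the γ-hydroxy Z-enoate then lactonises to the butenolide.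

**Step 8**
Reactants: 12 (2E,5E,9E)-6,10,14-trimethyl-2-{2-[(2R)-5-oxo-3-[(triethylsilyloxy)methyl]-2,5-dihydrofuran-2-yl]ethylidene}pentadeca-5,9,13-trienal
Product: 16 (2E)-4-[(2R)-3-(hydroxymethyl)-5-oxo-2,5-dihydrofuran-2-yl]-2-{2-[(4aS,8aS)-2,5,5,8a-tetramethyl-3,4,4a,5,6,7,8,8a-octahydronaphthalen-1-yl]ethyl}but-2-enal (target), via exocyclic alkene 13 (not isolated), via ring B trisubstituted alkene 14 (not isolated), via triethylsilyl ether 15 (not isolated)
Conditions: SnCl4 (4 equiv), (R)-2-(2-fluorobenzyloxy)-2'-hydroxy-1,1'-binaphthyl (4 equiv), toluene, −78 °C, 48 h; then CF3CO2H, −78 to 0 °C; then 1 M HCl, THF, rt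
Reagents that add atoms: none
Why: Proposed new method: the binaphthol proton, acidified by SnCl4 (Lewis acid-assisted chiral Brønsted acid, LBA), protonates the terminal isopropylidene of the chair–chair folded chain on one face; the two E-alkenes then add anti in sequence (C4–C5, then C9–C10) to give the trans-decalin C8 cation with 5S,10S, the SnCl4-bound formyl group keeps C13=C14 from closing a third ring, proton loss gives 13, 14 and some 15, CF3CO2H re-protonation funnels 13 and 14 into the tetrasubstituted Δ8(9) alkene 15 as the thermodynamic sink, and aqueous acid cleaves the silyl ether; the closest known reaction type is the LBA-induced enantioselective cationic polyene cyclization (homofarnesol to the 5S,10S ambrox series with the (R)-promoter) combined with acid equilibration of labdene alkene isomers.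

**Compound list**
1 | (2E,6E)-farnesyl bromide | CC(C)=CCC/C(C)=C/CC/C(C)=C/CBr | starting material
2 | 1,1-dimethoxypropan-2-one | COC(OC)C(C)=O | starting material
3 | (5E,9E)-1,1-dimethoxy-6,10,14-trimethylpentadeca-5,9,13-trien-2-one | COC(OC)C(=O)CC/C=C(\C)CC/C=C(\C)CCC=C(C)C | intermediate
4 | (2Z,6E,10E)-3-(dimethoxymethyl)-7,11,15-trimethylhexadeca-2,6,10,14-tetraene (mainly 2Z) | C/C=C(/CC/C=C(\C)CC/C=C(\C)CCC=C(C)C)C(OC)OC | intermediate
5 | (2E,5E,9E)-2-ethylidene-6,10,14-trimethylpentadeca-5,9,13-trienal | C/C=C(\CC/C=C(\C)CC/C=C(\C)CCC=C(C)C)C=O | intermediate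
6 | (1E,5E,9E)-1-(tert-butyldimethylsilyloxy)-2-ethenyl-6,10,14-trimethylpentadeca-1,5,9,13-tetraene | C=C/C(CC/C=C(\C)CC/C=C(\C)CCC=C(C)C)=C/O[Si](C)(C)C(C)(C)C | intermediate
7 | furan-3-ylmethanol | OCc1ccoc1 | starting material
8 | 3-[(triethylsilyloxy)methyl]furan | CC[Si](CC)(CC)OCc1ccoc1 | intermediate
9 | 5-hydroxy-4-[(triethylsilyloxy)methyl]furan-2(5H)-one (racemic hemiacetal) | O=C1C=C(CO[Si](CC)(CC)CC)C(O)O1 | intermediate
10 | methyl (2Z)-3-formyl-4-(triethylsilyloxy)but-2-enoate | COC(=O)/C=C(\C=O)CO[Si](CC)(CC)CC | intermediate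
11 | methyl (2Z,4R,6E,10E,14E)-7-formyl-4-hydroxy-11,15,19-trimethyl-3-[(triethylsilyloxy)methyl]icosa-2,6,10,14,18-pentaenoate | COC(=O)/C=C(CO[Si](CC)(CC)CC)\[C@H](O)C/C=C(/C=O)CC/C=C(\C)CC/C=C(\C)CCC=C(C)C | intermediate
12 | (2E,5E,9E)-6,10,14-trimethyl-2-{2-[(2R)-5-oxo-3-[(triethylsilyloxy)methyl]-2,5-dihydrofuran-2-yl]ethylidene}pentadeca-5,9,13-trienal | O=C/C(CC/C=C(\C)CC/C=C(\C)CCC=C(C)C)=C/C[C@H]1OC(=O)C=C1CO[Si](CC)(CC)CC | intermediate
13 | (2E)-4-[(2R)-5-oxo-3-[(triethylsilyloxy)methyl]-2,5-dihydrofuran-2-yl]-2-{2-[(1S,4aS,8aS)-5,5,8a-trimethyl-2-methylidenedecahydronaphthalen-1-yl]ethyl}but-2-enal | C=C1CC[C@H]2C(C)(C)CCC[C@]2(C)[C@H]1CC/C(C=O)=C\C[C@H]3OC(=O)C=C3CO[Si](CC)(CC)CC | intermediate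
14 | (2E)-4-[(2R)-5-oxo-3-[(triethylsilyloxy)methyl]-2,5-dihydrofuran-2-yl]-2-{2-[(1S,4aS,8aS)-2,5,5,8a-tetramethyl-1,4,4a,5,6,7,8,8a-octahydronaphthalen-1-yl]ethyl}but-2-enal | CC1=CC[C@H]2C(C)(C)CCC[C@]2(C)[C@H]1CC/C(C=O)=C\C[C@H]3OC(=O)C=C3CO[Si](CC)(CC)CC | intermediate
15 | (2E)-4-[(2R)-5-oxo-3-[(triethylsilyloxy)methyl]-2,5-dihydrofuran-2-yl]-2-{2-[(4aS,8aS)-2,5,5,8a-tetramethyl-3,4,4a,5,6,7,8,8a-octahydronaphthalen-1-yl]ethyl}but-2-enal | CC1=C(CC/C(C=O)=C\C[C@H]2OC(=O)C=C2CO[Si](CC)(CC)CC)[C@@]2(C)CCCC(C)(C)[C@@H]2CC1 | intermediate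
16 | (2E)-4-[(2R)-3-(hydroxymethyl)-5-oxo-2,5-dihydrofuran-2-yl]-2-{2-[(4aS,8aS)-2,5,5,8a-tetramethyl-3,4,4a,5,6,7,8,8a-octahydronaphthalen-1-yl]ethyl}but-2-enal | CC1=C(CC/C(C=O)=C\C[C@H]2OC(=O)C=C2CO)[C@@]2(C)CCCC(C)(C)[C@@H]2CC1 | target

**Totals**
Total step count: 8. Longest linear sequence: 5 steps (1, 2, 3, 7, 8; the branch 4, 5, 6, 7, 8 is equally long).

C16 and the decalin centres are set by two independent promoter-controlled events. The mirror image of 16 therefore forms only when both err, and the minor diastereomers are removed by chromatography.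

**Steps most likely to fail**

Step 8 (cationic bicyclization). The lactone and formyl oxygens bind SnCl4 and may erode the enantioselectivity. The activated aldehyde may also undergo Prins closure onto C8=C9, and the alkene equilibration may stop short or run on to skeletal rearrangement. The fallback sets out from 5 and moves the bicyclization to the C20 stage, where the chain carries a single Lewis-basic group. The same chiral acid followed by CF3CO2H converts 5 into the bicyclic enal (2E)-2-{2-[(4aS,8aS)-2,5,5,8a-tetramethyl-3,4,4a,5,6,7,8,8a-octahydronaphthalen-1-yl]ethyl}but-2-enal F1. TBSOTf and Et3N turn this into the bicyclic silyl dienol ether F2. The oxazaborolidinone-promoted vinylogous aldol addition of F2 to 10 gives the bicyclic hydroxy ester F3, which lactonises with PPTS. The fallback comes back to the route at 15, which is desilylated with 1 M HCl in THF as in step 8.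

Step 7 (asymmetric vinylogous aldol, together with the labile Z aldehyde 10 from step 6). The hindered, electron-poor aldehyde 10 may isomerise to the E form, react by conjugate addition, or give low or reversed facial selectivity. The fallback sets out from 9 and gives up promoter control at C16. Ac2O and pyridine convert 9 into the acetoxybutenolide 5-oxo-3-[(triethylsilyloxy)methyl]-2,5-dihydrofuran-2-yl acetate F4. BF3·OEt2 in CH2Cl2 at −78 °C ionises F4 to the furanone cation, which 6 attacks through its terminal carbon to give 12 as the racemate. Preparative chromatography on a chiral phase delivers 12, where the fallback comes back to the route. The unwanted antipode, the (2S) enantiomer of 12 F5, is racemised with catalytic Et3N through the achiral dienolate and separated again.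

Step 1 (enolate alkylation). Proton transfer, double alkylation or enolisation toward the acetal carbon may lower the yield. The fallback sets out from 1 and uses a stabilised enolate instead. Methyl 4,4-dimethoxy-3-oxobutanoate F6 is C-alkylated with 1 (K2CO3, acetone, reflux) to give the keto ester methyl (4E,8E)-2-(2,2-dimethoxyacetyl)-5,9,13-trimethyltetradeca-4,8,12-trienoate F7. Saponification with LiOH in THF/H2O and gentle warming at pH 5 decarboxylate it, and the fallback comes back to the route at 3.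

**Further compounds**
F1 | step 8 | (2E)-2-{2-[(4aS,8aS)-2,5,5,8a-tetramethyl-3,4,4a,5,6,7,8,8a-octahydronaphthalen-1-yl]ethyl}but-2-enal | CC1=C(CC/C(C=O)=C\C)[C@@]2(C)CCCC(C)(C)[C@@H]2CC1
F2 | step 8 | (1E)-1-(tert-butyldimethylsilyloxy)-2-{2-[(4aS,8aS)-2,5,5,8a-tetramethyl-3,4,4a,5,6,7,8,8a-octahydronaphthalen-1-yl]ethyl}buta-1,3-diene | CC1=C(CC/C(C=C)=C\O[Si](C)(C)C(C)(C)C)[C@@]2(C)CCCC(C)(C)[C@@H]2CC1
F3 | step 8 | methyl (2Z,4R,6E)-7-formyl-4-hydroxy-9-[(4aS,8aS)-2,5,5,8a-tetramethyl-3,4,4a,5,6,7,8,8a-octahydronaphthalen-1-yl]-3-[(triethylsilyloxy)methyl]nona-2,6-dienoate | COC(=O)/C=C(CO[Si](CC)(CC)CC)\[C@H](O)C/C=C(/C=O)CCC1=C(C)CC[C@H]2C(C)(C)CCC[C@]12C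
F4 | step 7 | 5-oxo-3-[(triethylsilyloxy)methyl]-2,5-dihydrofuran-2-yl acetate (racemic) | CC(=O)OC1OC(=O)C=C1CO[Si](CC)(CC)CC
F5 | step 7 | (2E,5E,9E)-6,10,14-trimethyl-2-{2-[(2S)-5-oxo-3-[(triethylsilyloxy)methyl]-2,5-dihydrofuran-2-yl]ethylidene}pentadeca-5,9,13-trienal | O=C/C(CC/C=C(\C)CC/C=C(\C)CCC=C(C)C)=C/C[C@@H]1OC(=O)C=C1CO[Si](CC)(CC)CC
F6 | step 1 | methyl 4,4-dimethoxy-3-oxobutanoate | COC(=O)CC(=O)C(OC)OC
F7 | step 1 | methyl (4E,8E)-2-(2,2-dimethoxyacetyl)-5,9,13-trimethyltetradeca-4,8,12-trienoate | COC(=O)C(C/C=C(\C)CC/C=C(\C)CCC=C(C)C)C(=O)C(OC)OC
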